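The data were computed with constants of no real substance.

Slowness lets us reckon this flask by hand: the feed of partner lasts 0.5 min, short beside the 8.0 min asked about, so we count partner as charged at mid-feed.

the same everywhere: starting material 0.050 M; catalyst 1.2 mM

| run | partner | remark | time |
|---|---|---|---|
| amber | 0.15 M (fed, over 30 s) | run made earlier |  |
| flask | 0.0750 M (fed, over 30 s) |  | 8.0 min |

amber run (percent of the starting material charged)

| time / min | starting material / % | target / % | isomer of the product / % | over-reaction product / % |
|---|---|---|---|---|
| 0.200 | 97.9 | 1.7 | 0.2 | 0.8 |
| 0.333 | 96.9 | 2.9 | 0.7 | 0.9 |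
| 0.417 | 94.3 | 6.0 | 0 | 1.4 |
| 0.667 | 88.6 | 12.2 | 0.7 | 2.1 |
| 1.00 | 77.3 | 18.3 | 0.5 | 1.6 |
| 1.50 | 68.5 | 24.5 | 1.8 | 4.2 |
| 2.50 | 54.5 | 30.7 | 3.0 | 11.4 |

(standard deviation of a reading: 1 percentage point)



* the species in which most of what was charged as starting material, at 8.0 min sits (target / starting material / over-reaction product / isomer of the product)
* the largest share itself, whichever of these holds it, in percent of the starting material charged

We carry one quantity, the pull κ, the rate per minute at which starting material is lost per mole per litre of free partner. The amber run, between 1.00 min and 2.50 min, with partner taken at its charge, gives the reading 1.55 M⁻¹ min⁻¹. Both flasks hold 1.2 mM of catalyst, so κ includes it.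

First the main step by itself. Starting material is the limiting reagent, and partner falls one for one with it, which integrates to 48.7 % left in the flask. Next the over-reaction: the amber readings give target a pull of 1.78 M⁻¹ min⁻¹, close to κ, so we use κ for both steps. That gives target 35.0 % and over-reaction product 16.3 %. Last the isomer: we take it as drawn from target, and for neither this step nor the over-reaction do we correct starting material, so our reckoning stays at 48.7 %, ahead of target.

The forecast also names starting material, at 44 %, lower than ours, on the grounds that “the rate starts at half the amber value and falls as partner is consumed by both steps”.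

The flask gives starting material at 47.1 %, target 27.2 % and over-reaction product 17.1 %.

    starting material + partner + catalyst ⇌ target + catalyst, rate k1*[starting material]*[partner]*[catalyst] forward; the back reaction follows from the equilibrium constant (K = 39.0 M⁻¹, k = 30.6 M⁻² s⁻¹)
    target ⇌ isomer of the product (K = 0.850, k = 0.00102 s⁻¹)
    partner + target → over-reaction product (k = 0.0320 M⁻¹ s⁻¹)

At 8.00 min the forward half-life of starting material in this flask is 7.9 min, about the length of the run, with partner at 53.3 % of its charge. κ on the partner midway between first and last amounts gives 50.1 % of starting material in this flask, beside 47.1 %. In the neighbour charged with 0.30 M of partner, 70.5 % of it left, κ gives 4.63 % beside 3.46 %, and its largest holder is over-reaction product at 80.3 %.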